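I decided to keep the books of this flask in X, not in Q, since the blue, grey and green runs were charged with the same 0.165 M of X and yet ended at 1%, 41% and 42% of their Q.

all flasks: X 0.165 M
- blue: Q 0.15 M; D 0.022 M; run made earlier
- grey: Q 0.15 M; D 0.090 M; run made earlier
- green: Q 0.22 M; D 0.045 M; run made earlier
- flask: Q 0.15 M; D 0.0450 M; time 25 min

- blue (time / min: Q / %, G / %, Z / %): 4.00: 37, 30, 36; 8.00: 21, 32, 47; 12.0: 7, 33, 50; 15.0: 10, 36, 52; 20.0: 5, 33, 54; 25.0: 1, 39, 55
- grey (time / min: Q / %, G / %, Z / %): 1.50: 68, 21, 11; 5.00: 45, 25, 30; 8.00: 39, 22, 34; 15.0: 40, 25, 37; 20.0: 41, 22, 36; 25.0: 41, 21, 38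
- green (time / min: Q / %, G / %, Z / %): 2.00: 59, 24, 12; 4.00: 43, 22, 30; 8.00: 43, 21, 32; 12.0: 46, 19, 35; 25.0: 42, 24, 34

(standard deviation of a reading: 2 percentage points)

1. the state of affairs at 25 min: stopped, and by what, or still going (X has run out first / it is still moving / all of Q has reacted / forward and back rates have come level)
2. how much of the Q has reacted by 25 min
3. how much G there is at 25 min, in percent of the Q charged
4. how much Z there is at 25 min, in percent of the Q charged

- the reaction counts as stopped when no species that holds the Q changes by six tenths of a point or more over the second half of the time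

The first entry was Q, and I booked one X for each Q reacted, which was my assumption. In the grey run Q stood level at 41%, so 0.0885 M of X went to Q and 0.0765 M stood as the second entry. Divided by the D charged, this gave 0.850, which I called the D toll, the moles of X lost apart from Q per mole of D charged. The green run read 0.831, and both values are readings that carry the scatter of a single Q value. The blue run then had room for 97.5% of its Q, and it read 99.0% reacted.

For the flask, the toll on 0.0450 M of D took 0.0383 M of the 0.165 M of X and left room for 0.127 M of Q, less than the 0.15 M charged. So I wrote X down as the limiting reagent and put the conversion at 84.7%. Taking G as 41.4% of the products, as in green's last reading, I put G at 35.1% and Z at 49.6%. Green's readings showed no change beyond their scatter after 8.00 min, earlier than 25 min, so I expected this flask to have stopped by then.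

The forecast, holding that “X exhaustion fits better”, gave "X has run out first", a conversion of 83%, G 33% and Z 50%, close to my figures but not the same.

The flask gave "X has run out first", with 81.0% of Q reacted, G at 31.8% and Z at 49.2%.

    Q + X → G, rate k1*[Q]*[X]^0.5 (k = 0.0152 M⁻⁰·⁵ s⁻¹)
    X + D → J (k = 0.153 M⁻¹ s⁻¹)
    G ⇌ Z (K = 1.55, k = 0.0107 s⁻¹)

At 25.0 min the flask held 0% of its X and 3.29% of its D, and one X goes with each D lost, so its toll came to 96.7% of the D charged against my 85.0%. With 0.60 M of Q in place of 0.15 M, my room of 0.127 M gives a conversion of 21.2%. That neighbour flask reached 23.7%, with 0% of its X and 49.6% of its D left, so its toll stood at 50.4% of the D charged.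

Readings and results are simulated with constants of no real substance, noise included.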